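**Retrosynthetic overview**

1. The target is traced back (phenol desilylation, Swern oxidation of the 11,12-diol, Yamaguchi esterification at O1, lactone reduction) to 1β,5α-dihydroxydrim-7-en-12,11-olide; the lactone (C12 carbonyl, C11–O) is a temporary ring that carries the ene-dialdehyde at a lower oxidation level.
2. Key disconnection C9–C10 (closes ring B): a hydrogen-atom-transfer (HAT) initiated radical cyclisation of a monocyclic ring A diol that bears an exocyclic C10=CH2 and, on C5, a (Z)-C6=C7 alkene attached to the α-carbon (C8) of a butenolide.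
3. Enabling feature: C10 is the methyl-bearing quaternary carbon of ring A, flanked by the oxygenated carbons C1 and C5. Its methyl can be masked as a methylene, so HAT unmasks a tertiary C10 radical, while C9 is the β-carbon of the C8–C12(=O) enoate unit of ring B and is held next to C10 by the C5–C6=C7–C8 tether.
4. The precursor comes from Sonogashira coupling and Lindlar reduction of a C5 ethynyl carbinol, made by epoxide-to-allylic-alcohol isomerisation, anti-epoxidation of a CBS-derived (R)-cyclohexenol, and Stork–Danheiser alkynylation of the vinylogous ester of 2,4,4-trimethylcyclohexane-1,3-dione.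
5. Ring order: ring A (step 1), butenolide ring bought (step 9), ring B (step 11). Stereocontrol: C1 by catalysis (step 4), C5 relayed from C1 (step 6), C10 and C9 relayed from C1/C5 in the key step.

Key step: step 11

Remark (numbering): drimane numbering is used for all intermediates (C4 = CMe2, C5 = ring-fusion carbinol carbon, C10 = methyl-bearing ring-fusion carbon, C1 = acyloxy carbon, C9 and C8 carry C11 and C12). β is the face of the C10 methyl group; the target is read as 1β-acyloxy, 5α-OH, 9α-H, 10β-CH3, i.e. (1R,5R,9R,10S), and all bicyclic intermediates have 9α-H and 10β-CH3.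
Remark (assumption): 3-bromofuran-2(5H)-one (14) is taken as a purchasable building block.

**Route**

Step 1
Reactants: 1 2-methylpentan-3-one; 2 methyl acrylate
Product: 4 2,4,4-trimethylcyclohexane-1,3-dione, via keto ester 3 (not isolated)
Conditions: KOtBu, THF, 0 °C to reflux; then aq. HCl
Reagents that add atoms: none
Why: Michael addition of the more substituted enolate of 1 to 2 followed by intramolecular Claisen condensation, driven by formation of the stabilised β-diketone enolate, should give the ring A dione that already holds C1–C5, C10 and the three methyl groups.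

Step 2
Reactants: 4 2,4,4-trimethylcyclohexane-1,3-dione
Product: 5 3-(2-methylpropoxy)-2,6,6-trimethylcyclohex-2-en-1-one
Conditions: iBuOH, TsOH·H2O (cat.), toluene, reflux, Dean–Stark
Reagents that add atoms: 2-methylpropan-1-ol, CC(C)CO
Why: Acid-catalysed enol ether (vinylogous ester) formation should take place at the less hindered carbonyl, leaving the ketone next to the gem-dimethyl carbon (future C5) as the only electrophilic site.

Step 3
Reactants: 5 3-(2-methylpropoxy)-2,6,6-trimethylcyclohex-2-en-1-one; 6 ethynyl(trimethyl)silane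
Product: 8 2,4,4-trimethyl-3-[(trimethylsilyl)ethynyl]cyclohex-2-en-1-one, via carbinol adduct 7 (not isolated)
Conditions: 6, n-BuLi, THF, −78 °C; add 5, −78 °C to rt; then 1 M HCl, rt
Reagents that add atoms: water, O
Why: Stork–Danheiser transposition: 1,2-addition of the slim lithium acetylide to the neopentyl ketone, then acid-induced loss of water and hydrolysis of the enol ether, should give the 3-alkynyl enone with C6 and C7 attached to C5.

Step 4
Reactants: 8 2,4,4-trimethyl-3-[(trimethylsilyl)ethynyl]cyclohex-2-en-1-one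
Product: 9 (1R)-2,4,4-trimethyl-3-[(trimethylsilyl)ethynyl]cyclohex-2-en-1-ol
Conditions: (S)-2-methyl-CBS-oxazaborolidine (20 mol %), BH3·SMe2, THF, −30 °C; then MeOH
Reagents that add atoms: none
Why: Corey–Bakshi–Shibata reduction, in which the α-methyl-substituted alkenyl arm acts as the large group, should give the (R)-allylic alcohol; this is the only stereocenter set by catalysis and becomes C1 of the target.

Step 5
Reactants: 9 (1R)-2,4,4-trimethyl-3-[(trimethylsilyl)ethynyl]cyclohex-2-en-1-ol
Product: 10 tert-butyldimethyl{[(1R)-2,4,4-trimethyl-3-[(trimethylsilyl)ethynyl]cyclohex-2-en-1-yl]oxy}silane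
Conditions: TBSCl, imidazole, DMF, rt
Reagents that add atoms: tert-butyldimethylsilyl chloride, CC(C)(C)[Si](C)(C)Cl
Why: Standard silylation turns the hydroxyl from a syn-directing into a bulky anti-directing group for the epoxidation.

Step 6
Reactants: 10 tert-butyldimethyl{[(1R)-2,4,4-trimethyl-3-[(trimethylsilyl)ethynyl]cyclohex-2-en-1-yl]oxy}silane
Product: 11 tert-butyldimethyl({(1S,5R,6S)-2,2,6-trimethyl-1-[(trimethylsilyl)ethynyl]-7-oxabicyclo[4.1.0]heptan-5-yl}oxy)silane (C5–C10 α-epoxide, trans to the C1 silyloxy group)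
Conditions: mCPBA, CH2Cl2, 0 °C
Reagents that add atoms: 3-chloroperbenzoic acid, OOC(=O)c1cccc(Cl)c1
Why: Prilezhaev epoxidation of the tetrasubstituted, most electron-rich alkene should occur on the face opposite the bulky silyloxy group, which places the future C5–O bond trans to the C1–O bond.

Step 7
Reactants: 11 the α-epoxide
Product: 12 (1R,5R)-5-[(tert-butyldimethylsilyl)oxy]-2,2-dimethyl-6-methylidene-1-[(trimethylsilyl)ethynyl]cyclohexan-1-ol
Conditions: Et2AlTMP (from 2,2,6,6-tetramethylpiperidine, n-BuLi, Et2AlCl), toluene, 0 °C; then H2O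
Reagents that add atoms: none
Why: Aluminium amide-mediated isomerisation of an epoxide to an allylic alcohol (syn β-elimination): the C10 methyl group is the only accessible source of β-hydrogen (C4 is quaternary, C6 is sp-hybridised), so the C10–O bond should break, leaving the oxygen on C5 with its configuration and creating the exocyclic C10=CH2.

Step 8
Reactants: 12 (1R,5R)-5-[(tert-butyldimethylsilyl)oxy]-2,2-dimethyl-6-methylidene-1-[(trimethylsilyl)ethynyl]cyclohexan-1-ol
Product: 13 (1S,3R)-1-ethynyl-6,6-dimethyl-2-methylidenecyclohexane-1,3-diol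
Conditions: Bu4NF, THF, 0 °C to rt
Reagents that add atoms: none
Why: Fluoride-mediated desilylation should remove the O-silyl and the C-silyl group in one operation.

Step 9
Reactants: 13 (1S,3R)-1-ethynyl-6,6-dimethyl-2-methylidenecyclohexane-1,3-diol; 14 3-bromofuran-2(5H)-one
Product: 15 3-{[(1S,5R)-1,5-dihydroxy-2,2-dimethyl-6-methylidenecyclohexyl]ethynyl}furan-2(5H)-one
Conditions: Pd(PPh3)2Cl2 (5 mol %), CuI (10 mol %), Et3N, THF, rt
Reagents that add atoms: none
Why: Sonogashira coupling of the terminal alkyne with the lactone-activated vinyl bromide should attach C8, C9, C11 and C12 in one step, with C11 and C12 already tied cis in the butenolide.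

Step 10
Reactants: 15 3-{[(1S,5R)-1,5-dihydroxy-2,2-dimethyl-6-methylidenecyclohexyl]ethynyl}furan-2(5H)-one
Product: 16 3-{(Z)-2-[(1R,5R)-1,5-dihydroxy-2,2-dimethyl-6-methylidenecyclohexyl]ethenyl}furan-2(5H)-one
Conditions: H2 (1 atm), Pd/CaCO3 poisoned with Pb(OAc)2 (Lindlar catalyst), quinoline, EtOAc, rt
Reagents that add atoms: none
Why: Lindlar semi-hydrogenation should give the (Z)-alkene by syn addition of hydrogen, the isolated 1,1-disubstituted alkene and the lactone alkene reacting much more slowly than the alkyne.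

Step 11
Reactants: 16 3-{(Z)-2-[(1R,5R)-1,5-dihydroxy-2,2-dimethyl-6-methylidenecyclohexyl]ethenyl}furan-2(5H)-one
Product: 18 1β,5α-dihydroxydrim-7-en-12,11-olide, via deconjugated lactone 17 (not isolated)
Conditions: Fe(acac)3 (30 mol %), PhSiH3, EtOH, 60 °C; then DBU (cat.), CH2Cl2, rt
Reagents that add atoms: none
Why: Hydrogen atom transfer from the iron hydride generated from Fe(acac)3 and PhSiH3 to the CH2 terminus of the electron-rich exocyclic alkene makes the C10 methyl group and a tertiary C10 radical, which adds to the butenolide β-carbon C9; the adduct radical (delocalised over C8, the lactone carbonyl and C6) is reduced by divalent iron to the dienolate, protonated, and the alkene is then brought into conjugation (C7=C8) by DBU through 17. The closest known reaction type is the iron-mediated reductive olefin coupling (HAT-initiated Giese addition), used intramolecularly to build quaternary centres and trans-decalins. Ring B closes in the 6-endo-trig mode with respect to C8=C9, the (Z)-C6=C7 alkene holding C9 within reach of C10. C10 is controlled by the ring A chair in which the 1β-hydroxyl and the C5 side chain are equatorial and the 5α-hydroxyl is axial: the β-face of the C10 radical is shielded by the axial 4β-methyl group, so C9 should bond to the α-face and the new methyl becomes axial (trans ring fusion). C9 is controlled by the lactone ring, which ties C11 cis to C12 and therefore into the outside, pseudo-equatorial (β) position of the half-chair transition state, leaving H9 axial (α). The step needs hydrogen atom transfer to the isolated 1,1-disubstituted alkene and not to the electron-poor dienyl lactone, which the preference of the metal hydride for electron-rich donor alkenes should secure, and attack at C9 and not at C8, which polarity matching and the stabilised adduct radical should secure.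

Step 12
Reactants: 18 1β,5α-dihydroxydrim-7-en-12,11-olide
Product: 19 drim-7-ene-1β,5α,11,12-tetraol
Conditions: iBu2AlH (excess), CH2Cl2, −78 to 0 °C; then H2O
Reagents that add atoms: none
Why: Hydride reduction of the unsaturated lactone by 1,2-addition should give the 11,12-diol without touching C9, which is not α to a carbonyl at this oxidation level.

Step 13
Reactants: 19 drim-7-ene-1β,5α,11,12-tetraol
Product: 20 11,12-bis(triethylsilyloxy)drim-7-ene-1β,5α-diol
Conditions: TESCl (2.2 equiv), imidazole, CH2Cl2, −20 to 0 °C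
Reagents that add atoms: triethylsilyl chloride, CC[Si](CC)(CC)Cl
Why: Chemoselective silylation: the two primary hydroxyls should react far faster than the neopentyl secondary C1 hydroxyl and the tertiary C5 hydroxyl.

Step 14
Reactants: 21 (E)-4-hydroxycinnamic acid (p-coumaric acid)
Product: 23 (E)-3-{4-[(tert-butyldimethylsilyl)oxy]phenyl}prop-2-enoic acid, via silyl ester 22 (not isolated)
Conditions: TBSCl (2.5 equiv), imidazole, DMF, rt; then AcOH/THF/H2O, rt
Reagents that add atoms: tert-butyldimethylsilyl chloride, CC(C)(C)[Si](C)(C)Cl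
Why: Bis-silylation followed by selective hydrolysis of the labile silyl ester should leave the aryl silyl ether and free the acid.

Step 15
Reactants: 20 11,12-bis(triethylsilyloxy)drim-7-ene-1β,5α-diol; 23 (E)-3-{4-[(tert-butyldimethylsilyl)oxy]phenyl}prop-2-enoic acid
Product: 25 1β-{(E)-3-[4-(tert-butyldimethylsilyloxy)phenyl]prop-2-enoyloxy}-11,12-bis(triethylsilyloxy)drim-7-en-5α-ol, via mixed anhydride 24 (not isolated)
Conditions: 23, 2,4,6-trichlorobenzoyl chloride, Et3N, THF, rt; then 20, DMAP, toluene, 50 °C
Reagents that add atoms: none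
Why: Yamaguchi esterification, suited to hindered secondary alcohols, should acylate O1 with retention at C1 (the C–O bond is not touched) while the tertiary C5 hydroxyl stays free.

Step 16
Reactants: 25 the silyl-protected ester
Product: 26 1β-{(E)-3-[4-(tert-butyldimethylsilyloxy)phenyl]prop-2-enoyloxy}drim-7-ene-5α,11,12-triol
Conditions: PPTS (cat.), MeOH/CH2Cl2, 0 °C
Reagents that add atoms: none
Why: Acid-catalysed methanolysis should remove the two primary triethylsilyl ethers while the phenolic tert-butyldimethylsilyl ether and the ester are stable.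

Step 17
Reactants: 26 the 11,12-diol
Product: 27 1β-{(E)-3-[4-(tert-butyldimethylsilyloxy)phenyl]prop-2-enoyloxy}-5α-hydroxydrim-7-ene-11,12-dial
Conditions: (COCl)2, DMSO, CH2Cl2, −78 °C; then Et3N, −78 to −30 °C
Reagents that add atoms: none
Why: Swern oxidation activates both primary hydroxyls before base is added, so no lactol or lactone should form, and the low temperature should preserve the base-labile C9 stereocenter.

Step 18
Reactants: 27 the silyl-protected dialdehyde
Product: 28 1β-[(E)-3-(4-hydroxyphenyl)prop-2-enoyloxy]-5α-hydroxydrim-7-ene-11,12-dial (CNP0323926.1)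
Conditions: Bu4NF, AcOH (1:1), THF, 0 °C
Reagents that add atoms: none
Why: Buffered fluoride desilylation should cleave the aryl silyl ether under near-neutral conditions that neither epimerise C9 nor eliminate the C5 hydroxyl.

**Compound list**

1 | 2-methylpentan-3-one | CCC(=O)C(C)C | starting material
2 | methyl acrylate | C=CC(=O)OC | starting material
3 | methyl 4,4-dimethyl-5-oxoheptanoate | CCC(=O)C(C)(C)CCC(=O)OC | intermediate
4 | 2,4,4-trimethylcyclohexane-1,3-dione | CC1C(=O)CCC(C)(C)C1=O | intermediate
5 | 3-(2-methylpropoxy)-2,6,6-trimethylcyclohex-2-en-1-one | CC(C)COC1=C(C)C(=O)C(C)(C)CC1 | intermediate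
6 | ethynyl(trimethyl)silane | C#C[Si](C)(C)C | starting material
7 | 3-(2-methylpropoxy)-2,6,6-trimethyl-1-[(trimethylsilyl)ethynyl]cyclohex-2-en-1-ol (racemic; lithium alkoxide in the flask) | CC(C)COC1=C(C)C(O)(C#C[Si](C)(C)C)C(C)(C)CC1 | intermediate
8 | 2,4,4-trimethyl-3-[(trimethylsilyl)ethynyl]cyclohex-2-en-1-one | CC1=C(C#C[Si](C)(C)C)C(C)(C)CCC1=O | intermediate
9 | (1R)-2,4,4-trimethyl-3-[(trimethylsilyl)ethynyl]cyclohex-2-en-1-ol | CC1(C)CC[C@@H](O)C(C)=C1C#C[Si](C)(C)C | intermediate
10 | tert-butyldimethyl{[(1R)-2,4,4-trimethyl-3-[(trimethylsilyl)ethynyl]cyclohex-2-en-1-yl]oxy}silane | CC1(C)CC[C@@H](O[Si](C)(C)C(C)(C)C)C(C)=C1C#C[Si](C)(C)C | intermediate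
11 | tert-butyldimethyl({(1S,5R,6S)-2,2,6-trimethyl-1-[(trimethylsilyl)ethynyl]-7-oxabicyclo[4.1.0]heptan-5-yl}oxy)silane | CC1(C)CC[C@@H](O[Si](C)(C)C(C)(C)C)[C@]2(C)O[C@]12C#C[Si](C)(C)C | intermediate
12 | (1R,5R)-5-[(tert-butyldimethylsilyl)oxy]-2,2-dimethyl-6-methylidene-1-[(trimethylsilyl)ethynyl]cyclohexan-1-ol | CC1(C)CC[C@@H](O[Si](C)(C)C(C)(C)C)C(=C)[C@@]1(O)C#C[Si](C)(C)C | intermediate
13 | (1S,3R)-1-ethynyl-6,6-dimethyl-2-methylidenecyclohexane-1,3-diol | CC1(C)CC[C@@H](O)C(=C)[C@@]1(O)C#C | intermediate
14 | 3-bromofuran-2(5H)-one | O=C1OCC=C1Br | starting material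
15 | 3-{[(1S,5R)-1,5-dihydroxy-2,2-dimethyl-6-methylidenecyclohexyl]ethynyl}furan-2(5H)-one | CC1(C)CC[C@@H](O)C(=C)[C@@]1(O)C#CC1=CCOC1=O | intermediate
16 | 3-{(Z)-2-[(1R,5R)-1,5-dihydroxy-2,2-dimethyl-6-methylidenecyclohexyl]ethenyl}furan-2(5H)-one | CC1(C)CC[C@@H](O)C(=C)[C@@]1(O)/C=C\C1=CCOC1=O | intermediate
17 | 1β,5α-dihydroxydrim-6-en-12,11-olide (C8 epimers) | CC1(C)CC[C@@H](O)[C@]2(C)[C@@H](COC3=O)C3C=C[C@@]12O | intermediate
18 | 1β,5α-dihydroxydrim-7-en-12,11-olide | CC1(C)CC[C@@H](O)[C@]2(C)[C@@H](COC3=O)C3=CC[C@@]12O | intermediate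
19 | drim-7-ene-1β,5α,11,12-tetraol | CC1(C)CC[C@@H](O)[C@]2(C)[C@@H](CO)C(CO)=CC[C@@]12O | intermediate
20 | 11,12-bis(triethylsilyloxy)drim-7-ene-1β,5α-diol | CC1(C)CC[C@@H](O)[C@]2(C)[C@@H](CO[Si](CC)(CC)CC)C(CO[Si](CC)(CC)CC)=CC[C@@]12O | intermediate
21 | (E)-4-hydroxycinnamic acid (p-coumaric acid) | OC(=O)/C=C/c1ccc(O)cc1 | starting material
22 | tert-butyldimethylsilyl (E)-3-{4-[(tert-butyldimethylsilyl)oxy]phenyl}prop-2-enoate | CC(C)(C)[Si](C)(C)OC(=O)/C=C/c1ccc(O[Si](C)(C)C(C)(C)C)cc1 | intermediate
23 | (E)-3-{4-[(tert-butyldimethylsilyl)oxy]phenyl}prop-2-enoic acid | OC(=O)/C=C/c1ccc(O[Si](C)(C)C(C)(C)C)cc1 | intermediate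
24 | (E)-3-{4-[(tert-butyldimethylsilyl)oxy]phenyl}prop-2-enoic 2,4,6-trichlorobenzoic anhydride | O=C(/C=C/c1ccc(O[Si](C)(C)C(C)(C)C)cc1)OC(=O)c1c(Cl)cc(Cl)cc1Cl | intermediate
25 | 1β-{(E)-3-[4-(tert-butyldimethylsilyloxy)phenyl]prop-2-enoyloxy}-11,12-bis(triethylsilyloxy)drim-7-en-5α-ol | CC1(C)CC[C@@H](OC(=O)/C=C/c2ccc(O[Si](C)(C)C(C)(C)C)cc2)[C@]2(C)[C@@H](CO[Si](CC)(CC)CC)C(CO[Si](CC)(CC)CC)=CC[C@@]12O | intermediate
26 | 1β-{(E)-3-[4-(tert-butyldimethylsilyloxy)phenyl]prop-2-enoyloxy}drim-7-ene-5α,11,12-triol | CC1(C)CC[C@@H](OC(=O)/C=C/c2ccc(O[Si](C)(C)C(C)(C)C)cc2)[C@]2(C)[C@@H](CO)C(CO)=CC[C@@]12O | intermediate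
27 | 1β-{(E)-3-[4-(tert-butyldimethylsilyloxy)phenyl]prop-2-enoyloxy}-5α-hydroxydrim-7-ene-11,12-dial | CC1(C)CC[C@@H](OC(=O)/C=C/c2ccc(O[Si](C)(C)C(C)(C)C)cc2)[C@]2(C)[C@@H](C=O)C(C=O)=CC[C@@]12O | intermediate
28 | 1β-[(E)-3-(4-hydroxyphenyl)prop-2-enoyloxy]-5α-hydroxydrim-7-ene-11,12-dial (CNP0323926.1) | CC1(C)CC[C@@H](OC(=O)/C=C/c2ccc(O)cc2)[C@]2(C)[C@@H](C=O)C(C=O)=CC[C@@]12O | target

**Step count and risks**

Total step count: 18. Longest linear sequence: 17 steps (steps 1–13 and 15–18); step 14 prepares the acyl donor.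

Steps most likely to fail:

Step 11. Hydrogen atom transfer to the (Z)-dienyl lactone may compete with transfer to the donor alkene, the C10 radical may be reduced before ring closure, or bonding may occur on the β-face of C10 (cis fusion). The fallback replaces the (Z)-alkene by a saturated C6 and an acetate leaving group on C7, which removes the conjugated diene and allows a chair-like transition state. It sets out from 13: hydroboration of the terminal alkyne with dicyclohexylborane and oxidation with NaBO3·4H2O should give the hydroxy aldehyde F1; a Nozaki–Hiyama–Kishi reaction of F1 with 14 (CrCl2, NiCl2 cat., DMF) should give the allylic alcohol F2 (both C7 epimers); acetylation (Ac2O, pyridine, DMAP) should give the diacetate F3. Under Fe(acac)3/PhSiH3/EtOH, ring B should then close by 6-endo Giese addition at C9 of a simple α-substituted butenolide, and the lactone enolate should expel the C7 acetate (E1cB) to give the C7=C8 alkene of the acetoxy lactone F4. Reduction of F4 with iBu2AlH cleaves lactone and acetate and comes back to the route at 19.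

Step 7. The Lewis-acidic aluminium reagent may ionise the propargylic C5–O bond and trigger a skeletal (semipinacol-type) rearrangement, or deprotonation may be slow or occur at the wrong site. The fallback sets out from 10 and uses a Schenck ene reaction with singlet oxygen (O2, tetraphenylporphyrin, visible light, CH2Cl2, −20 °C). All abstractable allylic hydrogens lie on the C10 side, so oxygen can only bond to C5, on the face opposite the silyloxy group, which should give the allylic hydroperoxide F5 with the exocyclic methylene already in place. Reduction of F5 with PPh3 comes back to the route at 12.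

Step 15. Acylation of the neopentyl, peri-crowded secondary C1 hydroxyl may be sluggish, and the mixed anhydride may decompose first. The fallback builds the cinnamate on the alcohol instead of delivering it intact. It sets out from 20: Steglich acylation with the small (diethoxyphosphoryl)acetic acid (DCC, DMAP cat., CH2Cl2) should give the phosphonoacetate F6. Horner–Wadsworth–Emmons olefination of F6 with 4-[(tert-butyldimethylsilyl)oxy]benzaldehyde (LiCl, DBU, MeCN) should give the (E)-ester and comes back to the route at 25.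

Further compounds
F1 | step 11 | 2-[(1R,5R)-1,5-dihydroxy-2,2-dimethyl-6-methylidenecyclohexyl]acetaldehyde | CC1(C)CC[C@@H](O)C(=C)[C@@]1(O)CC=O
F2 | step 11 | 3-{2-[(1R,5R)-1,5-dihydroxy-2,2-dimethyl-6-methylidenecyclohexyl]-1-hydroxyethyl}furan-2(5H)-one (both C7 epimers) | CC1(C)CC[C@@H](O)C(=C)[C@@]1(O)CC(O)C1=CCOC1=O
F3 | step 11 | C1,C7-di-O-acetyl derivative of F2 | CC1(C)CC[C@@H](OC(C)=O)C(=C)[C@@]1(O)CC(OC(C)=O)C1=CCOC1=O
F4 | step 11 | 1β-acetoxy-5α-hydroxydrim-7-en-12,11-olide | CC1(C)CC[C@@H](OC(C)=O)[C@]2(C)[C@@H](COC3=O)C3=CC[C@@]12O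
F5 | step 7 | C5 hydroperoxide corresponding to 12 (5α-OOH, C10=CH2, 1β-silyloxy) | CC1(C)CC[C@@H](O[Si](C)(C)C(C)(C)C)C(=C)[C@@]1(OO)C#C[Si](C)(C)C
F6 | step 15 | 1β-[(diethoxyphosphoryl)acetoxy]-11,12-bis(triethylsilyloxy)drim-7-en-5α-ol | CC1(C)CC[C@@H](OC(=O)CP(=O)(OCC)OCC)[C@]2(C)[C@@H](CO[Si](CC)(CC)CC)C(CO[Si](CC)(CC)CC)=CC[C@@]12O
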